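## Retrosynthetic overview

1. Feature: ring system B is the dihydrobenzofuran (primed atoms) that carries the 4-hydroxyphenyl group, and ring system A (unprimed) carries the guaiacyl group. In B, C3a' lies between C7a'–O1' and C4'–OH and para to the styryl carbon C6'. It is therefore C2 of a 5-substituted cyclohexane-1,3-dione in aromatised form, and C2'–C3' with its two aryl groups is the alkene of a protected resveratrol.
2. Key disconnection: C3'–C3a' and O1'–C2' form together in a chiral dirhodium carbenoid formal [3+2] between methyl 4-diazo-3,5-dioxocyclohexanecarboxylate and the stilbene, which closes the furan ring of B. Selenoxide dehydrogenation then makes the benzene ring of B.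
3. The C6' ester becomes CH2OH, then CHO, and a Horner–Wadsworth–Emmons reaction adds the 4-hydroxystyryl arm.
4. Ring system A comes last. C3a–C3 forms by lithiation between the two MOM ethers and addition to a 3,5-disilyloxybenzaldehyde. C3–C2 and C2–O1 form by [4+1] annulation of the derived ortho-quinone methide with a vanillin-derived chiral sulfonium benzylide.
5. Ring order: dihydrofuran of B, arene of B, dihydrofuran of A. Deallylation and global desilylation finish the synthesis.

Key step: step 8

Assumption: the absolute sense of induction of the (2S,5S)-thiolanium benzylide (step 25, by analogy with the sense this sulfide class shows in aldehyde epoxidation) is taken as drawn; the mirror-image sulfide is equally accessible if the sense proves opposite. Both enantiomers of Rh2(PTTL)4 (step 8) are equally accessible, and the one that furnishes (2R,3R)-12 is used.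

## Route

Step 1
Reactants: 1 3,5-dihydroxybenzoic acid
Product: 2 3,5-dioxocyclohexane-1-carboxylic acid
Conditions: H2 (60 bar), Raney Ni, NaOH (2.1 equiv), H2O, 50 °C; then aq HCl to pH 1
Reagents that add atoms: none
Why: Partial catalytic hydrogenation of a resorcinol in aqueous base stops at the 1,3-dione because the product is held as its reduction-resistant enolate, as in the classical conversion of resorcinol into cyclohexane-1,3-dione.

Step 2
Reactants: 2 3,5-dioxocyclohexane-1-carboxylic acid
Product: 4 methyl 3,5-dioxocyclohexane-1-carboxylate, via methyl enol ether 3 (not isolated)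
Conditions: MeOH, H2SO4 (cat.), reflux; then 1 M aq HCl, THF, rt
Reagents that add atoms: methanol CO; water O
Why: Fischer esterification also etherifies the enolised dione to the vinylogous ester 3, which dilute aqueous acid hydrolyses much faster than the saturated methyl ester.

Step 3
Reactants: 4 methyl 3,5-dioxocyclohexane-1-carboxylate
Product: 5 methyl 4-diazo-3,5-dioxocyclohexane-1-carboxylate
Conditions: 4-acetamidobenzenesulfonyl azide, Et3N, MeCN, 0 °C to rt
Reagents that add atoms: 4-acetamidobenzenesulfonyl azide CC(=O)Nc1ccc(cc1)S(=O)(=O)N=[N+]=[N-]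
Why: Regitz diazo transfer to the very acidic methylene between the two carbonyl groups of a cyclic 1,3-dione is fast with a sulfonyl azide and a tertiary amine.

Step 4
Reactants: 6 3,5-dihydroxybenzaldehyde
Product: 7 3,5-bis(methoxymethoxy)benzaldehyde
Conditions: MOMCl (2.5 equiv), i-Pr2NEt, CH2Cl2, 0 °C to rt
Reagents that add atoms: chloromethyl methyl ether COCCl
Why: Williamson-type O-alkylation of both phenols by the reactive chloromethyl ether under amine base leaves the aldehyde untouched.

Step 5
Reactants: 8 4-hydroxybenzyl alcohol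
Product: 9 diethyl (4-hydroxybenzyl)phosphonate
Conditions: P(OEt)3 (neat, excess), 150 °C
Reagents that add atoms: triethyl phosphite CCOP(OCC)OCC
Why: On heating the para-hydroxybenzyl alcohol loses water to a para-quinone methide that the phosphite traps, and Michaelis–Arbuzov-type dealkylation of the phosphonium ion gives the phosphonate.

Step 6
Reactants: 9 diethyl (4-hydroxybenzyl)phosphonate
Product: 10 diethyl [4-(triisopropylsilyloxy)benzyl]phosphonate
Conditions: TIPSCl, imidazole, DMF, rt
Reagents that add atoms: chlorotriisopropylsilane CC(C)[Si](Cl)(C(C)C)C(C)C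
Why: Imidazole-promoted silylation of the only hydroxyl group is a standard phenol protection, and the bulky silyl group should withstand the later alkoxide, organolithium and mild acid steps.

Step 7
Reactants: 7 3,5-bis(methoxymethoxy)benzaldehyde; 10 diethyl [4-(triisopropylsilyloxy)benzyl]phosphonate
Product: 11 (E)-3,5-bis(methoxymethoxy)-4'-(triisopropylsilyloxy)stilbene (differentially protected resveratrol)
Conditions: KOt-Bu, THF, 0 °C to rt
Reagents that add atoms: none
Why: Horner–Wadsworth–Emmons olefination of an aromatic aldehyde with a benzylic phosphonate anion gives the E-stilbene, and assembly from two pieces avoids having to tell the three phenols of resveratrol apart.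

Step 8
Reactants: 5 methyl 4-diazo-3,5-dioxocyclohexane-1-carboxylate; 11 (E)-3,5-bis(methoxymethoxy)-4'-(triisopropylsilyloxy)stilbene
Product: 12 methyl (2R,3R)-3-[3,5-bis(methoxymethoxy)phenyl]-4-oxo-2-[4-(triisopropylsilyloxy)phenyl]-2,3,4,5,6,7-hexahydro-1-benzofuran-6-carboxylate (trans; C6 epimers)
Conditions: Rh2(PTTL)4 (dirhodium tetrakis[N-phthaloyl-tert-leucinate], 2 mol %) of the required handedness, PhCF3, 60 °C, 5 (2 equiv) added slowly by syringe pump
Reagents that add atoms: none
Why: Proposed new method: Rh2(PTTL)4 expels N2 from 5, and the strongly electrophilic diacyl carbenoid is attacked by the alkene carbon of 11 that bears the 3,5-bis(MOM-oxy)phenyl ring, so that C3'–C3a' forms while positive charge builds up at the carbon next to the 4-silyloxyphenyl ring. The closest known reaction types are the achiral Rh2(OAc)4- or copper-catalysed formal [3+2] annulation of cyclic 2-diazo-1,3-diones (or their iodonium ylides) with styrenes and enol ethers to 2,3-dihydrofurans and the racemic Mn(OAc)3 oxidative annulation of 1,3-diones, and what is new is a 1,2-diarylethene as partner under enantiocontrol. The one new ring (O1'–C2'–C3'–C3a'–C7a') closes by O-alkylation of the dione enolate by the benzylic cation (five-membered, enolate C=C inside the ring) or, equivalently, by Cloke–Wilson-type ring expansion of a transient spirocyclopropane. C3' is set in the C–C bond-forming event, where the phthalimido walls of the catalyst pocket must select one alkene face; C2' follows from closure anti to the C3' aryl group, which gives the trans and also more stable isomer; C6 forms as a mixture and is erased in step 9. The step needs regioselectivity, secured by a para-oxygen donor on one aryl ring against two non-donating meta oxygens on the other, and chemoselectivity for the alkene over the arenes and acetal oxygens, which slow addition of 5 in a non-coordinating solvent should help.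

Step 9
Reactants: 12 methyl (2R,3R)-3-[3,5-bis(methoxymethoxy)phenyl]-4-oxo-2-[4-(triisopropylsilyloxy)phenyl]-hexahydrobenzofuran-6-carboxylate
Product: 14 methyl (2R,3R)-3-[3,5-bis(methoxymethoxy)phenyl]-4-hydroxy-2-[4-(triisopropylsilyloxy)phenyl]-2,3-dihydro-1-benzofuran-6-carboxylate, via C5 phenylselenide 13 (not isolated)
Conditions: LiN(i-Pr)2 (1.2 equiv), THF, −78 °C; PhSeCl, −78 °C; then 30% H2O2, pyridine, CH2Cl2, 0 °C to rt
Reagents that add atoms: none
Why: Enolate selenenylation and selenoxide syn-elimination add one ring double bond and the cross-conjugated dienone tautomerises at once to the phenol, so selenenylation at C5 or at C6 leads to the same arene, the C6 centre disappears, and C2' and C3', which carry no acidic hydrogen, are untouched.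

Step 10
Reactants: 14 phenol ester
Product: 15 methyl (2R,3R)-3-[3,5-bis(methoxymethoxy)phenyl]-4-(triisopropylsilyloxy)-2-[4-(triisopropylsilyloxy)phenyl]-2,3-dihydro-1-benzofuran-6-carboxylate
Conditions: TIPSOTf, 2,6-lutidine, CH2Cl2, 0 °C
Reagents that add atoms: triisopropylsilyl trifluoromethanesulfonate CC(C)[Si](OS(=O)(=O)C(F)(F)F)(C(C)C)C(C)C
Why: The silyl triflate is reactive enough to silylate the hindered C4' phenol next to the C3' aryl group under non-nucleophilic base.

Step 11
Reactants: 15 bis-silyl ester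
Product: 16 {(2R,3R)-3-[3,5-bis(methoxymethoxy)phenyl]-4-(triisopropylsilyloxy)-2-[4-(triisopropylsilyloxy)phenyl]-2,3-dihydro-1-benzofuran-6-yl}methanol
Conditions: i-Bu2AlH (3 equiv), CH2Cl2, −78 to 0 °C
Reagents that add atoms: none
Why: Hydride reduction of the aromatic ester with i-Bu2AlH removes the only group that would not survive the organolithium step and spares acetals and aryl silyl ethers.

Step 12
Reactants: 6 3,5-dihydroxybenzaldehyde
Product: 17 3,5-bis(triisopropylsilyloxy)benzaldehyde
Conditions: TIPSCl (2.4 equiv), imidazole, DMF, rt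
Reagents that add atoms: chlorotriisopropylsilane CC(C)[Si](Cl)(C(C)C)C(C)C
Why: Standard imidazole-promoted silylation of both phenols gives a non-enolisable aldehyde whose protecting groups fall in the final fluoride step.

Step 13
Reactants: 16 benzylic alcohol; 17 3,5-bis(triisopropylsilyloxy)benzaldehyde
Product: 19 diol carrying a 4-{[3,5-bis(triisopropylsilyloxy)phenyl](hydroxy)methyl}-3,5-bis(methoxymethoxy)phenyl group at C3' (carbinol epimers), via dilithiated arene 18 (not isolated)
Conditions: n-BuLi (2.2 equiv), THF, 0 °C; then 17, −78 to 0 °C; H2O quench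
Reagents that add atoms: none
Why: In this directed ortho-metalation the first equivalent of n-BuLi forms the alkoxide, the second is guided by both MOM ethers to the C–H between them, and the aryllithium adds 1,2 to the aldehyde; running it before the styryl arm exists excludes carbolithiation of a stilbene, and the new carbinol centre is removed in step 14.

Step 14
Reactants: 19 diol
Product: 20 (2R,3R)-3-{4-[3,5-bis(triisopropylsilyloxy)benzoyl]-3,5-bis(methoxymethoxy)phenyl}-4-(triisopropylsilyloxy)-2-[4-(triisopropylsilyloxy)phenyl]-2,3-dihydro-1-benzofuran-6-carbaldehyde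
Conditions: Dess–Martin periodinane (3 equiv), CH2Cl2, 0 °C to rt
Reagents that add atoms: none
Why: Dess–Martin oxidation converts the primary and the hindered secondary benzylic alcohol in one operation under near-neutral conditions, giving an acid-stable ketone in place of an easily ionised benzhydrol.

Step 15
Reactants: 20 keto aldehyde; 10 diethyl [4-(triisopropylsilyloxy)benzyl]phosphonate
Product: 21 ketone carrying the (E)-4-(triisopropylsilyloxy)styryl group at C6'
Conditions: KOt-Bu, THF, −78 to 0 °C (phosphonate anion preformed)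
Reagents that add atoms: none
Why: The Horner–Wadsworth–Emmons reaction is E-selective and chemoselective, because the aldehyde is attacked rapidly while the diaryl ketone flanked by two ortho substituents is too hindered for a benzylic phosphonate anion.

Step 16
Reactants: 21 bis-MOM ketone
Product: 22 2,6-dihydroxybenzophenone (both MOM ethers removed)
Conditions: 3 M aq HCl (cat.), MeOH–THF, 45 °C
Reagents that add atoms: none
Why: Acid-catalysed acetal exchange with methanol cleaves the MOM ethers, which are activated by the ortho carbonyl group, while the aryl TIPS ethers, the ketone and the silyl-deactivated benzylic ether C2'–O1' should tolerate these mild conditions.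

Step 17
Reactants: 22 2,6-dihydroxybenzophenone
Product: 23 2-allyloxy-6-hydroxybenzophenone
Conditions: allyl bromide (1.05 equiv), K2CO3, acetone, 45 °C
Reagents that add atoms: allyl bromide C=CCBr
Why: In this Williamson ether synthesis the two hydroxyl groups are equivalent by rotation of the ring, and after the first alkylation the remaining one is locked in a hydrogen bond to the ketone, so the reaction should stop at the mono-ether, a small group that cannot migrate to a neighbouring alkoxide.

Step 18
Reactants: 23 2-allyloxy-6-hydroxybenzophenone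
Product: 24 ortho-hydroxybenzhydrol (carbinol epimers)
Conditions: LiAlH4, THF, −20 to 0 °C
Reagents that add atoms: none
Why: Hydride reduction with LiAlH4 overcomes the hindrance of the diaryl ketone at low temperature, and the configuration of the new carbinol is irrelevant because this carbon becomes planar in step 25.

Step 19
Reactants: 24 ortho-hydroxybenzhydrol
Product: 25 2-[aryl(tosyl)methyl]phenol (sulfone, epimers at the benzhydryl carbon)
Conditions: p-TolSO2H (1.5 equiv), CH2Cl2, rt
Reagents that add atoms: 4-methylbenzenesulfinic acid Cc1ccc(cc1)S(=O)O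
Why: In this SN1 substitution the sulfinic acid ionises the electron-rich benzhydrol and captures the cation at sulfur, giving the storable sulfone that is the usual base-triggered precursor of ortho-quinone methides.

Step 20
Reactants: 26 vanillin
Product: 27 3-methoxy-4-(triisopropylsilyloxy)benzaldehyde
Conditions: TIPSCl, imidazole, DMF, rt
Reagents that add atoms: chlorotriisopropylsilane CC(C)[Si](Cl)(C(C)C)C(C)C
Why: This is standard imidazole-promoted silylation of the single phenol.

Step 21
Reactants: 27 3-methoxy-4-(triisopropylsilyloxy)benzaldehyde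
Product: 28 [3-methoxy-4-(triisopropylsilyloxy)phenyl]methanol
Conditions: NaBH4, MeOH, 0 °C
Reagents that add atoms: none
Why: Borohydride reduction of an aromatic aldehyde is fast and leaves the aryl silyl ether intact.

Step 22
Reactants: 29 (2R,5R)-hexane-2,5-diol
Product: 30 (2R,5R)-hexane-2,5-diyl dimethanesulfonate
Conditions: MsCl, Et3N, CH2Cl2, 0 °C
Reagents that add atoms: methanesulfonyl chloride CS(=O)(=O)Cl
Why: Mesylation takes place at oxygen and therefore retains both stereocentres.

Step 23
Reactants: 30 (2R,5R)-hexane-2,5-diyl dimethanesulfonate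
Product: 31 (2S,5S)-2,5-dimethylthiolane
Conditions: Na2S·9H2O, EtOH, rt to 40 °C
Reagents that add atoms: sodium sulfide [Na+].[Na+].[S-2]
Why: Two successive SN2 displacements by sulfide, the second a 5-exo-tet ring closure, invert both centres cleanly and give the C2-symmetric trans-thiolane.

Step 24
Reactants: 28 [3-methoxy-4-(triisopropylsilyloxy)phenyl]methanol; 31 (2S,5S)-2,5-dimethylthiolane
Product: 32 (2S,5S)-1-[3-methoxy-4-(triisopropylsilyloxy)benzyl]-2,5-dimethylthiolanium trifluoromethanesulfonate
Conditions: TfOH (1.0 equiv), CH2Cl2, −20 to 0 °C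
Reagents that add atoms: trifluoromethanesulfonic acid OS(=O)(=O)C(F)(F)F
Why: In this acid-promoted SN1 alkylation the electron-rich benzylic alcohol ionises and the sulfide captures the cation irreversibly beside a non-nucleophilic counter-ion, and the C2 symmetry of the sulfide means that only one sulfonium salt can form.

Step 25
Reactants: 25 sulfone; 32 chiral sulfonium triflate
Product: 35 (2S,3S)-4-allyloxy-3-[3,5-bis(triisopropylsilyloxy)phenyl]-2-[3-methoxy-4-(triisopropylsilyloxy)phenyl]-6-[(2R,3R)-ring system B]-2,3-dihydro-1-benzofuran (hexa-TIPS allyl ether of the target), via sulfonium benzylide 33 (not isolated), via ortho-quinone methide 34 (not isolated)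
Conditions: Cs2CO3 (3 equiv), MeCN–CH2Cl2, −20 °C to rt
Reagents that add atoms: none
Why: Proposed new method: Cs2CO3 triggers 1,4-elimination of sulfinate from the phenoxide of 25 to the ortho-quinone methide 34 and deprotonates 32 to the benzylide 33, whose conjugate addition to the methide carbon (C2–C3 bond, made irreversible by rearomatisation) is followed by 5-exo-tet displacement of the sulfide by the phenoxide with inversion (O1–C2 bond), the anti-arranged zwitterion giving the trans ring; the closest known reaction type is the trans-selective [4+1] annulation of sulfone-derived ortho-quinone methides with achiral sulfonium ylides, and what is new is that the C2-symmetric thiolane, which shields one face of its benzylide in aldehyde epoxidations, must fix C2 and, through the trans relationship, C3, because the stereocentres of ring system B are too remote to help.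

Step 26
Reactants: 35 hexa-TIPS allyl ether
Product: 36 hexa-TIPS ether with free C4 hydroxyl
Conditions: Pd(PPh3)4 (5 mol %), morpholine, THF, rt
Reagents that add atoms: none
Why: In this Tsuji–Trost deallylation zerovalent palladium ionises the allyl aryl ether to a π-allyl complex that morpholine captures, under neutral conditions that touch neither the stilbene, the silyl ethers nor the stereocentres.

Step 27
Reactants: 36 hexa-TIPS ether
Product: 37 Gnetin K
Conditions: Bu4NF (7 equiv), AcOH (7 equiv), THF, 0 °C, under argon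
Reagents that add atoms: none
Why: Fluoride cleaves all six aryl silyl ethers, driven by Si–F bond formation, and the acetic acid buffer keeps the liberated phenols protonated so that base-induced opening of the 2-aryl dihydrofuran rings and air oxidation are suppressed.

## Compound list

1 | 3,5-dihydroxybenzoic acid | OC(=O)c1cc(O)cc(O)c1 | starting material
2 | 3,5-dioxocyclohexane-1-carboxylic acid | OC(=O)C1CC(=O)CC(=O)C1 | intermediate
3 | methyl 3-methoxy-5-oxocyclohex-3-ene-1-carboxylate (racemic, not isolated) | COC(=O)C1CC(=O)C=C(OC)C1 | intermediate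
4 | methyl 3,5-dioxocyclohexane-1-carboxylate | COC(=O)C1CC(=O)CC(=O)C1 | intermediate
5 | methyl 4-diazo-3,5-dioxocyclohexane-1-carboxylate | COC(=O)C1CC(=O)C(=[N+]=[N-])C(=O)C1 | intermediate
6 | 3,5-dihydroxybenzaldehyde | O=Cc1cc(O)cc(O)c1 | starting material
7 | 3,5-bis(methoxymethoxy)benzaldehyde | COCOc1cc(C=O)cc(OCOC)c1 | intermediate
8 | 4-hydroxybenzyl alcohol | OCc1ccc(O)cc1 | starting material
9 | diethyl (4-hydroxybenzyl)phosphonate | CCOP(=O)(Cc1ccc(O)cc1)OCC | intermediate
10 | diethyl [4-(triisopropylsilyloxy)benzyl]phosphonate | CCOP(=O)(Cc1ccc(O[Si](C(C)C)(C(C)C)C(C)C)cc1)OCC | intermediate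
11 | (E)-3,5-bis(methoxymethoxy)-4'-(triisopropylsilyloxy)stilbene | COCOc1cc(OCOC)cc(/C=C/c2ccc(O[Si](C(C)C)(C(C)C)C(C)C)cc2)c1 | intermediate
12 | methyl (2R,3R)-3-[3,5-bis(methoxymethoxy)phenyl]-4-oxo-2-[4-(triisopropylsilyloxy)phenyl]-2,3,4,5,6,7-hexahydro-1-benzofuran-6-carboxylate (C6 epimers) | COCOc1cc(OCOC)cc(c1)[C@@H]1C2=C(CC(CC2=O)C(=O)OC)O[C@H]1c1ccc(O[Si](C(C)C)(C(C)C)C(C)C)cc1 | intermediate
13 | 5-phenylselanyl derivative of 12 (epimers at C5 and C6, not isolated) | COCOc1cc(OCOC)cc(c1)[C@@H]1C2=C(CC(C(=O)OC)C([Se]c3ccccc3)C2=O)O[C@H]1c1ccc(O[Si](C(C)C)(C(C)C)C(C)C)cc1 | intermediate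
14 | methyl (2R,3R)-3-[3,5-bis(methoxymethoxy)phenyl]-4-hydroxy-2-[4-(triisopropylsilyloxy)phenyl]-2,3-dihydro-1-benzofuran-6-carboxylate | COCOc1cc(OCOC)cc(c1)[C@@H]1c2c(O)cc(cc2O[C@H]1c1ccc(O[Si](C(C)C)(C(C)C)C(C)C)cc1)C(=O)OC | intermediate
15 | 4-O-TIPS ether of 14 | COCOc1cc(OCOC)cc(c1)[C@@H]1c2c(O[Si](C(C)C)(C(C)C)C(C)C)cc(cc2O[C@H]1c1ccc(O[Si](C(C)C)(C(C)C)C(C)C)cc1)C(=O)OC | intermediate
16 | {(2R,3R)-3-[3,5-bis(methoxymethoxy)phenyl]-4-(triisopropylsilyloxy)-2-[4-(triisopropylsilyloxy)phenyl]-2,3-dihydro-1-benzofuran-6-yl}methanol | COCOc1cc(cc(OCOC)c1)[C@@H]2c3c(O[Si](C(C)C)(C(C)C)C(C)C)cc(CO)cc3O[C@H]2c2ccc(O[Si](C(C)C)(C(C)C)C(C)C)cc2 | intermediate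
17 | 3,5-bis(triisopropylsilyloxy)benzaldehyde | O=Cc1cc(O[Si](C(C)C)(C(C)C)C(C)C)cc(O[Si](C(C)C)(C(C)C)C(C)C)c1 | intermediate
18 | lithium alkoxide of 16 lithiated between the two MOM ethers (not isolated) | COCOc1cc(cc(OCOC)c1[Li])[C@@H]2c3c(O[Si](C(C)C)(C(C)C)C(C)C)cc(CO[Li])cc3O[C@H]2c2ccc(O[Si](C(C)C)(C(C)C)C(C)C)cc2 | intermediate
19 | diol: 16 bearing a [3,5-bis(triisopropylsilyloxy)phenyl](hydroxy)methyl group between the MOM ethers (carbinol epimers) | COCOc1cc(cc(OCOC)c1C(O)c4cc(O[Si](C(C)C)(C(C)C)C(C)C)cc(O[Si](C(C)C)(C(C)C)C(C)C)c4)[C@@H]2c3c(O[Si](C(C)C)(C(C)C)C(C)C)cc(CO)cc3O[C@H]2c2ccc(O[Si](C(C)C)(C(C)C)C(C)C)cc2 | intermediate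
20 | keto aldehyde: (2R,3R)-3-{4-[3,5-bis(triisopropylsilyloxy)benzoyl]-3,5-bis(methoxymethoxy)phenyl}-4-(triisopropylsilyloxy)-2-[4-(triisopropylsilyloxy)phenyl]-2,3-dihydro-1-benzofuran-6-carbaldehyde | COCOc1cc(cc(OCOC)c1C(=O)c4cc(O[Si](C(C)C)(C(C)C)C(C)C)cc(O[Si](C(C)C)(C(C)C)C(C)C)c4)[C@@H]2c3c(O[Si](C(C)C)(C(C)C)C(C)C)cc(C=O)cc3O[C@H]2c2ccc(O[Si](C(C)C)(C(C)C)C(C)C)cc2 | intermediate
21 | bis-MOM ketone with the (E)-4-(triisopropylsilyloxy)styryl group at C6' | COCOc1cc(cc(OCOC)c1C(=O)c4cc(O[Si](C(C)C)(C(C)C)C(C)C)cc(O[Si](C(C)C)(C(C)C)C(C)C)c4)[C@@H]2c3c(O[Si](C(C)C)(C(C)C)C(C)C)cc(/C=C/c5ccc(O[Si](C(C)C)(C(C)C)C(C)C)cc5)cc3O[C@H]2c2ccc(O[Si](C(C)C)(C(C)C)C(C)C)cc2 | intermediate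
22 | 2,6-dihydroxybenzophenone derived from 21 | Oc1cc(cc(O)c1C(=O)c4cc(O[Si](C(C)C)(C(C)C)C(C)C)cc(O[Si](C(C)C)(C(C)C)C(C)C)c4)[C@@H]2c3c(O[Si](C(C)C)(C(C)C)C(C)C)cc(/C=C/c5ccc(O[Si](C(C)C)(C(C)C)C(C)C)cc5)cc3O[C@H]2c2ccc(O[Si](C(C)C)(C(C)C)C(C)C)cc2 | intermediate
23 | 2-allyloxy-6-hydroxybenzophenone derived from 22 | C=CCOc1cc(cc(O)c1C(=O)c4cc(O[Si](C(C)C)(C(C)C)C(C)C)cc(O[Si](C(C)C)(C(C)C)C(C)C)c4)[C@@H]2c3c(O[Si](C(C)C)(C(C)C)C(C)C)cc(/C=C/c5ccc(O[Si](C(C)C)(C(C)C)C(C)C)cc5)cc3O[C@H]2c2ccc(O[Si](C(C)C)(C(C)C)C(C)C)cc2 | intermediate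
24 | ortho-hydroxybenzhydrol derived from 23 (carbinol epimers) | C=CCOc1cc(cc(O)c1C(O)c4cc(O[Si](C(C)C)(C(C)C)C(C)C)cc(O[Si](C(C)C)(C(C)C)C(C)C)c4)[C@@H]2c3c(O[Si](C(C)C)(C(C)C)C(C)C)cc(/C=C/c5ccc(O[Si](C(C)C)(C(C)C)C(C)C)cc5)cc3O[C@H]2c2ccc(O[Si](C(C)C)(C(C)C)C(C)C)cc2 | intermediate
25 | benzhydryl 4-tolyl sulfone derived from 24 (epimers at the benzhydryl carbon) | C=CCOc1cc(cc(O)c1C(c4cc(O[Si](C(C)C)(C(C)C)C(C)C)cc(O[Si](C(C)C)(C(C)C)C(C)C)c4)S(=O)(=O)c6ccc(C)cc6)[C@@H]2c3c(O[Si](C(C)C)(C(C)C)C(C)C)cc(/C=C/c5ccc(O[Si](C(C)C)(C(C)C)C(C)C)cc5)cc3O[C@H]2c2ccc(O[Si](C(C)C)(C(C)C)C(C)C)cc2 | intermediate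
26 | vanillin | COc1cc(C=O)ccc1O | starting material
27 | 3-methoxy-4-(triisopropylsilyloxy)benzaldehyde | COc1cc(C=O)ccc1O[Si](C(C)C)(C(C)C)C(C)C | intermediate
28 | [3-methoxy-4-(triisopropylsilyloxy)phenyl]methanol | COc1cc(CO)ccc1O[Si](C(C)C)(C(C)C)C(C)C | intermediate
29 | (2R,5R)-hexane-2,5-diol | C[C@@H](O)CC[C@@H](C)O | starting material
30 | (2R,5R)-hexane-2,5-diyl dimethanesulfonate | C[C@@H](OS(C)(=O)=O)CC[C@@H](C)OS(C)(=O)=O | intermediate
31 | (2S,5S)-2,5-dimethylthiolane | C[C@H]1CC[C@H](C)S1 | intermediate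
32 | (2S,5S)-1-[3-methoxy-4-(triisopropylsilyloxy)benzyl]-2,5-dimethylthiolanium trifluoromethanesulfonate | C[C@H]1CC[C@H](C)[S+]1Cc1ccc(O[Si](C(C)C)(C(C)C)C(C)C)c(OC)c1.[O-]S(=O)(=O)C(F)(F)F | intermediate
33 | benzylide of 32 (not isolated) | C[C@H]1CC[C@H](C)[S+]1[CH-]c1ccc(O[Si](C(C)C)(C(C)C)C(C)C)c(OC)c1 | intermediate
34 | ortho-quinone methide from 25 (exocyclic alkene geometry not defined, not isolated) | C=CCOC1=CC(=CC(=O)C1=Cc4cc(O[Si](C(C)C)(C(C)C)C(C)C)cc(O[Si](C(C)C)(C(C)C)C(C)C)c4)[C@@H]2c3c(O[Si](C(C)C)(C(C)C)C(C)C)cc(/C=C/c5ccc(O[Si](C(C)C)(C(C)C)C(C)C)cc5)cc3O[C@H]2c2ccc(O[Si](C(C)C)(C(C)C)C(C)C)cc2 | intermediate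
35 | (2S,3S,2'R,3'R)-4-O-allyl-hexa-O-TIPS Gnetin K | COc1cc([C@H]2Oc3cc([C@@H]4c5c(O[Si](C(C)C)(C(C)C)C(C)C)cc(/C=C/c6ccc(O[Si](C(C)C)(C(C)C)C(C)C)cc6)cc5O[C@H]4c4ccc(O[Si](C(C)C)(C(C)C)C(C)C)cc4)cc(OCC=C)c3[C@@H]2c2cc(O[Si](C(C)C)(C(C)C)C(C)C)cc(O[Si](C(C)C)(C(C)C)C(C)C)c2)ccc1O[Si](C(C)C)(C(C)C)C(C)C | intermediate
36 | (2S,3S,2'R,3'R)-hexa-O-TIPS Gnetin K (C4 hydroxyl free) | COc1cc([C@H]2Oc3cc([C@@H]4c5c(O[Si](C(C)C)(C(C)C)C(C)C)cc(/C=C/c6ccc(O[Si](C(C)C)(C(C)C)C(C)C)cc6)cc5O[C@H]4c4ccc(O[Si](C(C)C)(C(C)C)C(C)C)cc4)cc(O)c3[C@@H]2c2cc(O[Si](C(C)C)(C(C)C)C(C)C)cc(O[Si](C(C)C)(C(C)C)C(C)C)c2)ccc1O[Si](C(C)C)(C(C)C)C(C)C | intermediate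
37 | Gnetin K, (2S,3S,2'R,3'R) | COc1cc([C@H]2Oc3cc([C@@H]4c5c(O)cc(/C=C/c6ccc(O)cc6)cc5O[C@H]4c4ccc(O)cc4)cc(O)c3[C@@H]2c2cc(O)cc(O)c2)ccc1O | target

## Step count and risks

Total step count: 27. Longest linear sequence: 17 steps (1–3, 8–11, 13–19, 25–27). The branch through steps 5–7 is equally long.

**1. Step 8.** The 1,2-disubstituted alkene may intercept the carbenoid too slowly. Carbene dimerisation, or attack on the MOM-activated arene or the acetal oxygens, could then take over. The catalyst pocket may also discriminate the two alkene faces poorly.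

The fallback uses known chemistry and sets out from 4 and 11, which are heated with Mn(OAc)3·2H2O in AcOH at about 50 °C. The dione radical adds to the same alkene carbon, and a second equivalent of trivalent manganese oxidises the benzylic radical next to the silyloxyphenyl ring to the cation. The enol oxygen then closes trans. This gives 12 as the racemate, that is, together with the (2S,3S)-enantiomer of the annulation product F1. The conditions of step 9 carry the racemate through 13 and the (2S,3S)-configured phenylselenide F2 to 14 and the (2S,3S)-enantiomer of the phenol ester F3. Preparative HPLC on an amylose carbamate chiral phase removes F3, and the route is rejoined at 14.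

**2. Step 25.** The chiral benzylide may show poor facial selectivity towards the planar quinone methide. The semi-stabilised ylide may also decay, or the quinone methide oligomerise, faster than the two hindered partners combine.

The fallback uses known chemistry, gives up reagent control and relies on separation. It sets out from 28 and 25. Alcohol 28, tetrahydrothiophene and TfOH give the achiral 1-[3-methoxy-4-(triisopropylsilyloxy)benzyl]tetrahydrothiophenium triflate F4. With Cs2CO3 its tetrahydrothiophenium benzylide F5 undergoes the established trans-selective [4+1] annulation with 34 generated from 25. This should give 35 together with the (2R,3R,2'R,3'R)-diastereomer of the annulation product F6. The two are diastereomers, so preparative HPLC should separate them, and the route is rejoined at 35.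

**3. Step 9.** Enolisation may be unselective among the three acidic sites and lead to multiple selenenylation. Selenium electrophiles may attack the MOM-activated ring. The oxidative work-up may also overshoot and dehydrogenate the dihydrofuran, which would destroy both stereocentres.

The fallback replaces enolate chemistry by soft enolisation and hydride abstraction, and it sets out from 12. TIPSOTf and Et3N in CH2Cl2 at 0 °C give the cross-conjugated 4-(triisopropylsilyloxy)-2,3,6,7-tetrahydrobenzofuran dienol ether F7. DDQ (1.1 equiv, CH2Cl2, 0 °C) abstracts hydride from C7', and loss of the acidic C6' proton aromatises the ring. The silyl group stays on oxygen, so the route is rejoined directly at 15 and step 10 is skipped.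

## Further compounds

F1 | step 8 | methyl (2S,3S)-3-[3,5-bis(methoxymethoxy)phenyl]-4-oxo-2-[4-(triisopropylsilyloxy)phenyl]-2,3,4,5,6,7-hexahydro-1-benzofuran-6-carboxylate (enantiomer of 12) | COCOc1cc(OCOC)cc(c1)[C@H]1C2=C(CC(CC2=O)C(=O)OC)O[C@@H]1c1ccc(O[Si](C(C)C)(C(C)C)C(C)C)cc1
F2 | step 8 | (2S,3S)-configured 5-phenylselanyl ketone (enantiomeric series of 13) | COCOc1cc(OCOC)cc(c1)[C@H]1C2=C(CC(C(=O)OC)C([Se]c3ccccc3)C2=O)O[C@@H]1c1ccc(O[Si](C(C)C)(C(C)C)C(C)C)cc1
F3 | step 8 | methyl (2S,3S)-3-[3,5-bis(methoxymethoxy)phenyl]-4-hydroxy-2-[4-(triisopropylsilyloxy)phenyl]-2,3-dihydro-1-benzofuran-6-carboxylate (enantiomer of 14) | COCOc1cc(OCOC)cc(c1)[C@H]1c2c(O)cc(cc2O[C@@H]1c1ccc(O[Si](C(C)C)(C(C)C)C(C)C)cc1)C(=O)OC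
F4 | step 25 | 1-[3-methoxy-4-(triisopropylsilyloxy)benzyl]tetrahydrothiophenium trifluoromethanesulfonate | COc1cc(C[S+]2CCCC2)ccc1O[Si](C(C)C)(C(C)C)C(C)C.[O-]S(=O)(=O)C(F)(F)F
F5 | step 25 | benzylide of F4 | COc1cc([CH-][S+]2CCCC2)ccc1O[Si](C(C)C)(C(C)C)C(C)C
F6 | step 25 | (2R,3R,2'R,3'R)-4-O-allyl-hexa-O-TIPS diastereomer of 35 | COc1cc([C@@H]2Oc3cc([C@@H]4c5c(O[Si](C(C)C)(C(C)C)C(C)C)cc(/C=C/c6ccc(O[Si](C(C)C)(C(C)C)C(C)C)cc6)cc5O[C@H]4c4ccc(O[Si](C(C)C)(C(C)C)C(C)C)cc4)cc(OCC=C)c3[C@H]2c2cc(O[Si](C(C)C)(C(C)C)C(C)C)cc(O[Si](C(C)C)(C(C)C)C(C)C)c2)ccc1O[Si](C(C)C)(C(C)C)C(C)C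
F7 | step 9 | methyl (2R,3R)-3-[3,5-bis(methoxymethoxy)phenyl]-4-(triisopropylsilyloxy)-2-[4-(triisopropylsilyloxy)phenyl]-2,3,6,7-tetrahydro-1-benzofuran-6-carboxylate (C6 epimers) | COCOc1cc(OCOC)cc(c1)[C@@H]1C2=C(CC(C=C2O[Si](C(C)C)(C(C)C)C(C)C)C(=O)OC)O[C@H]1c1ccc(O[Si](C(C)C)(C(C)C)C(C)C)cc1
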